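The data were computed on assumed constants; the scatter is artificial.

I drew the flask's curve from two earlier runs.

| flask | substrate | gas phase | catalyst | remark | time |
|---|---|---|---|---|---|
| green | 0.11 M (fed, over 12 min) | 23 mM (held) | 2.8 mM | run made earlier; the fed solution adds 0.10 times the starting volume |  |
| red | 0.11 M (fed, over 12 min) | 23 mM (held) | 4.1 mM | run made earlier; the fed solution adds 0.10 times the starting volume |  |
| flask | 0.11 M (fed, over 12 min) | 23 mM (held) | 5.5 mM | the fed solution adds 0.10 times the starting volume | 4.0 h |

| run | time / h | target / % | substrate / % |
|---|---|---|---|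
| green | 0.0833 | 11.9 | 27.8 |
| green | 0.200 | 39.5 | 50.9 |
| green | 0.417 | 56.6 | 21.8 |
| green | 1.00 | 42.1 | 13.3 |
| green | 2.50 | 17.5 | 6.4 |
| red | 0.0833 | 13.4 | 26.2 |
| red | 0.200 | 44.1 | 46.1 |
| red | 0.417 | 58.3 | 21.7 |
| red | 1.00 | 41.9 | 13.5 |
| red | 2.50 | 17.0 | 5.7 |

(standard deviation of a reading: 0.5 percentage points)

- every charge counts on the volume at the start, and the solution that is fed holds the whole dose
- the numbers in the tables scatter by 0.5 percentage points (one standard deviation)
- at the start none of the gas phase is in solution
- percentages count the whole charge, also what has not yet gone in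

1. when, up to 4.0 h, the flask holds most target
2. the amount of target, in percent of the substrate charged, at that time

The green run started low, with 11.9% target at 0.0833 h, and climbed to 39.5% as the feed ended at 0.200 h. Substrate still stood above target there, at 50.9%, but by 0.417 h target had crossed it, reading 56.6% against 21.8%. In the green readings the knee lay near that time. The red run, with 4.1 mM catalyst against 2.8 mM, read 58.3% there.

After the knee the two runs lay together, at 42.1% and 41.9% at 1.00 h. So I carried one quantity, the half-life of the late fall, the time in which target drops to half of what stood. I treated this as a pseudo-first-order fall, with the gas held. The green readings gave 1.18 h. Counted from the red reading at 0.417 h over the time allowed, that half-life took target towards zero and gave me, as my own estimate for the flask, 7.11% at 4.0 h.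

The forecast put the best at 0.35 h with 59.5%, saying: “Target peaks when the substrate-to-target ratio falls to about 0.4”.

The flask gave 60.5% at 0.343 h, which is 1.00 percentage point above the forecast.

    substrate + dissolved gas → uncatalysed product (k = 1.75 M⁻¹ min⁻¹)
    substrate + dissolved gas + catalyst ⇌ catalyst + target (K = 122 M⁻¹, k = 3810 M⁻² min⁻¹)
    gas phase ⇌ dissolved gas, rate k3*(csat - [dissolved gas]) (kL = 0.645 min⁻¹)

The flask ended with 6.93% target at 4.00 h. Its fall from the best spans 3.12 half-lives of 1.18 h, or 3.68 h, against the 3.66 h that passed. The neighbour flask, charged with 0.44 M substrate, reached a best of 52.7% and held 7.60% target at 4.00 h. Its fall spans 2.80 half-lives, which at the same half-life is 3.30 h.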